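Radermachol is cut at the bond between its ring-ketone carbon and the ortho carbon of the benzene ring attached to the furan α-carbon. The central six-membered ring (ketone carbon, the diketone α-carbon shared with the seven-membered ring, furan Cβ and Cα, two benzene carbons) is thus read as the 6π-electrocyclisation product of an α-oxoketene: the C(=O)–C=C(OH) unit is the acylketene, the furan C=C and its phenyl group the diene. The precursor is a furan-fused benzocycloheptenedione bearing phenyl on the furan and a methyl ester on the CH between ketone and furan. This ester first enables Dieckmann closure of the seven-membered ring, then on heating loses methanol, cyclises and tautomerises to radermachol in one operation.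

Key step: step 7

Remark: radermachol has no stereocentre and its side-chain alkene carries two identical methyl groups, so there is no enantiomer or E/Z isomer to control; the stereocentres of the racemic intermediates 3, 4, 11 and 13 all disappear along the route.

Step 1
Reactants: 1 1-phenylpent-4-en-1-one; 2 methyl bromoacetate
Product: 3 methyl 3-benzoylhex-5-enoate (racemic)
Conditions: LDA, THF, −78 °C; then 2, −78 → 0 °C
Reagents that add atoms: none
Why: Kinetic enolate alkylation: LDA deprotonates the only enolisable position of the aryl ketone and the lithium enolate is C-alkylated by the reactive α-bromo ester (SN2), the new stereocentre forming as a racemate that is destroyed when the furan is made.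

Step 2
Reactants: 3 methyl 3-benzoylhex-5-enoate
Product: 5 methyl 2-(2-phenylfuran-3-yl)acetate, via keto aldehyde 4 (not isolated)
Conditions: O3, CH2Cl2–MeOH, −78 °C; Me2S, −78 °C → rt; then TsOH·H2O (cat.), PhMe, 80 °C
Reagents that add atoms: ozone, [O-][O+]=O
Why: Ozonolysis with reductive work-up cleaves only the terminal alkene to the 1,4-keto aldehyde 4, which under acid catalysis undergoes Paal–Knorr cyclodehydration to the aromatic furan (the stereocentre of 3 becomes furan C3).

Step 3
Reactants: 5 methyl 2-(2-phenylfuran-3-yl)acetate
Product: 6 methyl 2-(5-bromo-2-phenylfuran-3-yl)acetate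
Conditions: NBS (1.0 equiv), DMF, 0 °C, dark
Reagents that add atoms: N-bromosuccinimide, O=C1CCC(=O)N1Br
Why: Electrophilic aromatic bromination of the furan with NBS should occur at the only free α-position (C5), which is far more reactive than C4 or the phenyl ring, while dark, polar conditions suppress radical bromination of the CH2 group.

Step 4
Reactants: 6 methyl 2-(5-bromo-2-phenylfuran-3-yl)acetate; 7 methyl 2-(chlorocarbonyl)benzoate
Product: 8 methyl 2-[2-bromo-4-(2-methoxy-2-oxoethyl)-5-phenylfuran-3-carbonyl]benzoate
Conditions: SnCl4 (2.5 equiv), CH2Cl2, −20 → 0 °C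
Reagents that add atoms: none
Why: Friedel–Crafts acylation: with both α-positions blocked (Br, Ph) the acylium ion from 7 can only attack furan C4, which is more electron-rich than the phenyl ring, and the mild Lewis acid at low temperature should leave the C–Br bond and both esters intact.

Step 5
Reactants: 8 methyl 2-[2-bromo-4-(2-methoxy-2-oxoethyl)-5-phenylfuran-3-carbonyl]benzoate; 9 4,4,5,5-tetramethyl-2-(2-methylprop-1-en-1-yl)-1,3,2-dioxaborolane
Product: 10 methyl 2-[4-(2-methoxy-2-oxoethyl)-2-(2-methylprop-1-en-1-yl)-5-phenylfuran-3-carbonyl]benzoate
Conditions: Pd(dppf)Cl2 (cat.), K3PO4, 1,4-dioxane–H2O (10:1), 80 °C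
Reagents that add atoms: none
Why: Suzuki–Miyaura coupling: oxidative addition into the 2-bromofuran is accelerated by the neighbouring aroyl group, and the alkenyl pinacol boronate transfers the 2-methylprop-1-enyl group under mildly basic conditions that the two methyl esters and the ketone tolerate (no E/Z issue, since the alkene terminus carries two methyl groups).

Step 6
Reactants: 10 methyl 2-[4-(2-methoxy-2-oxoethyl)-2-(2-methylprop-1-en-1-yl)-5-phenylfuran-3-carbonyl]benzoate
Product: 11 methyl 3-(2-methylprop-1-en-1-yl)-4,9-dioxo-1-phenyl-9,10-dihydro-4H-benzo[4,5]cyclohepta[1,2-c]furan-10-carboxylate (racemic, enolisable)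
Conditions: NaHMDS (2.2 equiv), THF, −78 → 0 °C; then 1 M HCl
Reagents that add atoms: none
Why: Dieckmann condensation (intramolecular Claisen): the enolate of the furylacetate attacks the benzoate ester in a 7-exo-trig closure preorganised by the furan and o-phenylene units, the diaryl ketone cannot enolise, and deprotonation of the β-keto ester product by the second equivalent of base drives the reaction; the new stereocentre C10 is racemic and is lost in step 7.

Step 7
Reactants: 11 methyl 3-(2-methylprop-1-en-1-yl)-4,9-dioxo-1-phenyl-9,10-dihydro-4H-benzo[4,5]cyclohepta[1,2-c]furan-10-carboxylate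
Product: 14 radermachol, via acylketene 12 (not isolated), via cyclised dienone 13 (not isolated)
Conditions: Ph2O (0.01 M), 220–240 °C, Ar sweep (−MeOH)
Reagents that add atoms: none
Why: The enol tautomer of β-keto ester 11 should lose methanol thermally through a six-membered transition state to give α-oxoketene 12, whose ketene C=C, the furan C10a=C1 bond and one C=C of the 1-phenyl group form a cisoid hexatriene held in place by the ring system. Thermal 6π-electrocyclisation joins the ketene carbon to the phenyl ortho carbon to give dienone 13, and a hydrogen shift (enolisation) re-aromatises the benzene and furan rings and delivers the hydrogen-bonded enol of the triketone, radermachol. The closest known reaction types are acylketene generation by thermolysis of β-keto esters and the electrocyclic closure of aryl-substituted vinylketenes to naphthols (final stage of the Danheiser benzannulation; carbocyclic counterpart of the Conrad–Limpach and Gould–Jacobs thermal cyclisations). One ring is closed, the central six-membered ring, by a 6π-electrocyclic closure that is formally a 6-endo acylation of the arene. No stereocentre remains in 14; the sp3 centre of 13 is transient. The step needs intramolecular capture of the ketene in preference to dimerisation or addition to the side-chain alkene; this is secured by the 1,6-relationship between the ketene carbon and the two equivalent ortho carbons, by high dilution and removal of methanol, and by the absence of acid, which would attack the 2-methylprop-1-enylfuran.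

Compound list
1 | 1-phenylpent-4-en-1-one | C=CCCC(=O)c1ccccc1 | starting material
2 | methyl bromoacetate | COC(=O)CBr | starting material
3 | methyl 3-benzoylhex-5-enoate (racemic) | COC(=O)CC(CC=C)C(=O)c1ccccc1 | intermediate
4 | methyl 3-benzoyl-5-oxopentanoate (racemic keto aldehyde, not isolated) | COC(=O)CC(CC=O)C(=O)c1ccccc1 | intermediate
5 | methyl 2-(2-phenylfuran-3-yl)acetate | COC(=O)Cc1ccoc1-c1ccccc1 | intermediate
6 | methyl 2-(5-bromo-2-phenylfuran-3-yl)acetate | COC(=O)Cc1cc(Br)oc1-c1ccccc1 | intermediate
7 | methyl 2-(chlorocarbonyl)benzoate | COC(=O)c1ccccc1C(Cl)=O | starting material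
8 | methyl 2-[2-bromo-4-(2-methoxy-2-oxoethyl)-5-phenylfuran-3-carbonyl]benzoate | COC(=O)Cc1c(C(=O)c2ccccc2C(=O)OC)c(Br)oc1-c1ccccc1 | intermediate
9 | 4,4,5,5-tetramethyl-2-(2-methylprop-1-en-1-yl)-1,3,2-dioxaborolane | CC(C)=CB1OC(C)(C)C(C)(C)O1 | starting material
10 | methyl 2-[4-(2-methoxy-2-oxoethyl)-2-(2-methylprop-1-en-1-yl)-5-phenylfuran-3-carbonyl]benzoate | COC(=O)Cc1c(C(=O)c2ccccc2C(=O)OC)c(C=C(C)C)oc1-c1ccccc1 | intermediate
11 | methyl 3-(2-methylprop-1-en-1-yl)-4,9-dioxo-1-phenyl-9,10-dihydro-4H-benzo[4,5]cyclohepta[1,2-c]furan-10-carboxylate (racemic; furan 3,4-fused to a benzocycloheptenedione, ester on the CH between ketone and furan) | COC(=O)C1C(=O)c2ccccc2C(=O)c2c(C=C(C)C)oc(-c3ccccc3)c21 | intermediate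
12 | 3-(2-methylprop-1-en-1-yl)-10-(oxomethylidene)-1-phenyl-4H-benzo[4,5]cyclohepta[1,2-c]furan-4,9(10H)-dione (acylketene, not isolated) | O=C=C1C(=O)c2ccccc2C(=O)c2c(C=C(C)C)oc(-c3ccccc3)c21 | intermediate
13 | cyclised dienone: non-aromatised keto tautomer of 14 with an sp3 C–H at the newly bonded benzene carbon and exocyclic C=C bonds at the former furan Cβ and Cα (racemic, not isolated) | CC(C)=CC1=C2C(=O)c3ccccc3C(=O)C3=C2C(O1)=C1C=CC=CC1C3=O | intermediate
14 | radermachol | CC(C)=Cc1oc2c3c(c(O)c4ccccc4c(=O)c13)C(=O)c1ccccc1-2 | target

Total step count: 7. Longest linear sequence: 7 steps (1 → 14).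

Steps most likely to fail

Step 7: methanol loss may need temperatures at which the alkenylfuran degrades, or the ketene may be captured intermolecularly before it cyclises. The fallback closes the ring by a cationic route before the acid-labile side chain is attached. It sets out from 8, which would be taken through the same Dieckmann closure (NaHMDS, THF) to the bromo β-keto ester methyl 3-bromo-4,9-dioxo-1-phenyl-9,10-dihydro-4H-benzo[4,5]cyclohepta[1,2-c]furan-10-carboxylate F1. In conc. H2SO4 (or Eaton's reagent) the ester carbonyl of F1 should acylate the phenyl ring in an intramolecular Friedel–Crafts reaction, giving the 3-bromo analogue of radermachol F2. Suzuki–Miyaura coupling of F2 with 9 (Pd(dppf)Cl2, K3PO4) then returns to the route at 14.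

Step 4: the Lewis acid may cause ipso attack or bromine migration on the 2-bromofuran, open the furan ring, or direct acylation to the phenyl ring. The fallback introduces the aroyl group by cross-coupling without any Lewis acid. It sets out from 6, which would be brominated a second time at C4 (NBS, DMF, rt) to methyl 2-(4,5-dibromo-2-phenylfuran-3-yl)acetate F3. Site-selective Suzuki–Miyaura coupling of F3 with 9 at the more reactive α-bromide should give methyl 2-[4-bromo-5-(2-methylprop-1-en-1-yl)-2-phenylfuran-3-yl]acetate F4. Carbonylative Suzuki–Miyaura coupling of F4 with [2-(methoxycarbonyl)phenyl]boronic acid under CO (Pd(OAc)2/Xantphos, K2CO3, PhMe, 80 °C) returns to the route at 10.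

Step 6: closure of the seven-membered ring may lose to intermolecular Claisen condensation or to addition of the enolate to the diaryl ketone of a second molecule. The fallback makes the two C–C bonds of that ring in the opposite order, so that ring closure is an electrophilic substitution. It sets out from 6, whose lithium enolate (LiHMDS, 2.2 equiv, THF, −78 °C) would be C-acylated with phthalic anhydride to 2-[2-(5-bromo-2-phenylfuran-3-yl)-3-methoxy-3-oxopropanoyl]benzoic acid F5. Activation of F5 as its mixed anhydride (TFAA, CH2Cl2; then SnCl4) should close the ring by intramolecular Friedel–Crafts acylation at furan C4, the only position the tether can reach, giving the bromo β-keto ester F1 described above. Suzuki–Miyaura coupling of F1 with 9 under anhydrous conditions (Pd(dppf)Cl2, K3PO4, dioxane) returns to the route at 11.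

Further compounds
F1 | step 7 | methyl 3-bromo-4,9-dioxo-1-phenyl-9,10-dihydro-4H-benzo[4,5]cyclohepta[1,2-c]furan-10-carboxylate (racemic) | COC(=O)C1C(=O)c2ccccc2C(=O)c2c(Br)oc(-c3ccccc3)c21
F2 | step 7 | 3-bromo analogue of radermachol (Br in place of the 2-methylprop-1-enyl group) | Brc1oc2c3c(c(O)c4ccccc4c(=O)c13)C(=O)c1ccccc1-2
F3 | step 4 | methyl 2-(4,5-dibromo-2-phenylfuran-3-yl)acetate | COC(=O)Cc1c(Br)c(Br)oc1-c1ccccc1
F4 | step 4 | methyl 2-[4-bromo-5-(2-methylprop-1-en-1-yl)-2-phenylfuran-3-yl]acetate | COC(=O)Cc1c(Br)c(C=C(C)C)oc1-c1ccccc1
F5 | step 6 | 2-[2-(5-bromo-2-phenylfuran-3-yl)-3-methoxy-3-oxopropanoyl]benzoic acid (racemic) | COC(=O)C(C(=O)c1ccccc1C(=O)O)c1cc(Br)oc1-c1ccccc1
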